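**Retrosynthetic overview**

1. The three MOM ethers are removed last, and the C4 carbonyl is unveiled only after ring closure, by desilylation and oxidation of a C4 silyl-protected alcohol.
2. Key disconnection O1–C8a: in the target O1 joins the sp3 stereocentre C2 (benzylic to ring B) to the aromatic carbon C8a of ring A. Ring C is therefore closed by palladium-catalysed arylation of the (S)-C2 hydroxyl with a C8a triflate, which makes the aryl–oxygen bond and leaves the C2–O bond untouched.
3. The open-chain precursor (C2 carbinol, C4 silyl ether) comes from oxazaborolidine-controlled reduction of the C2 aryl ketone, which is made by a C3–C4 aldol of the ring B methyl ketone enolate with the ring A triflyloxy aldehyde, then silylation.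
4. The ring A aldehyde comes from 2,4,6-trihydroxybenzaldehyde (C-prenylation, bis-MOM protection, triflation). The ring B ketone comes from 4-bromo-2-methoxyphenol (MOM protection, prenylation at the C–H between Br and OMe, Br–Li exchange and acetylation).
5. Ring order: rings A and B are aromatic from the start; ring C is the only ring formed, in step 10.

Key step: step 10

Assumption: C4 is carried as both epimers from step 7 to step 11 and converges at the ketone in step 12; in step 2 the hydroxyl between formyl and prenyl is taken to be the one left free; ring B is built from 4-bromo-2-methoxyphenol rather than vanillin so that the bromine fixes the prenylation site. "Prenyl" means 3-methylbut-2-en-1-yl throughout.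

**Route**

Step 1
Reactants: 1 2,4,6-trihydroxybenzaldehyde; 2 prenyl bromide
Product: 3 2,4,6-trihydroxy-3-prenylbenzaldehyde
Conditions: DBU (1 equiv), THF, 0 °C → rt
Reagents that add atoms: none
Why: C-alkylation of the ambident phloroglucinol-type phenoxide by the allylic bromide should occur at a ring carbon between two oxygens, and the two free ring positions of 1 are equivalent, so only one mono-C-prenyl isomer can form.

Step 2
Reactants: 3 2,4,6-trihydroxy-3-prenylbenzaldehyde
Product: 4 2-hydroxy-4,6-bis(methoxymethoxy)-3-prenylbenzaldehyde
Conditions: MOMCl (2.1 equiv), i-Pr2NEt, CH2Cl2, 0 °C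
Reagents that add atoms: chloromethyl methyl ether (MOMCl), COCCl
Why: Phenol O-alkylation (MOM ether formation) should cap O4 and O6 first, because the C2 hydroxyl is wedged between formyl and prenyl and held in a hydrogen bond to the formyl oxygen.

Step 3
Reactants: 4 2-hydroxy-4,6-bis(methoxymethoxy)-3-prenylbenzaldehyde
Product: 5 2-formyl-3,5-bis(methoxymethoxy)-6-prenylphenyl trifluoromethanesulfonate
Conditions: Tf2O, pyridine, CH2Cl2, −20 → 0 °C
Reagents that add atoms: trifluoromethanesulfonic anhydride (Tf2O), O=S(=O)(OS(=O)(=O)C(F)(F)F)C(F)(F)F
Why: O-sulfonylation of the remaining phenol with the highly electrophilic anhydride should overcome the hydrogen bond and the flanking groups and gives the aryl triflate that marks C8a for the coupling.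

Step 4
Reactants: 6 4-bromo-2-methoxyphenol
Product: 7 4-bromo-2-methoxy-1-(methoxymethoxy)benzene
Conditions: MOMCl, i-Pr2NEt, CH2Cl2, 0 °C → rt
Reagents that add atoms: chloromethyl methyl ether (MOMCl), COCCl
Why: Routine MOM ether formation on an unhindered phenol gives a group that survives the organolithium, enolate, borane and palladium steps and leaves together with the ring A MOM ethers at the end.

Step 5
Reactants: 7 4-bromo-2-methoxy-1-(methoxymethoxy)benzene; 2 prenyl bromide
Product: 10 1-bromo-3-methoxy-4-(methoxymethoxy)-2-prenylbenzene, via aryllithium 8 (not isolated), via arylcopper 9 (not isolated)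
Conditions: LiN(i-Pr)2 (LDA), THF, −78 °C; CuBr·SMe2, −78 °C; 2, −78 → 0 °C
Reagents that add atoms: none
Why: Deprotonative ortho-metalation then copper-mediated allylic substitution: the ring C–H flanked by bromine and methoxy is the most acidic and is removed by the amide base without bromine–lithium exchange, transmetalation to copper forestalls aryne formation, and the arylcopper should attack prenyl bromide at its unhindered primary carbon.

Step 6
Reactants: 10 1-bromo-3-methoxy-4-(methoxymethoxy)-2-prenylbenzene
Product: 12 1-[3-methoxy-4-(methoxymethoxy)-2-prenylphenyl]ethan-1-one, via aryllithium 11 (not isolated)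
Conditions: n-BuLi, THF, −78 °C; MeC(O)N(OMe)Me, −78 → 0 °C; aq. NH4Cl
Reagents that add atoms: N-methoxy-N-methylacetamide, CC(=O)N(C)OC
Why: Bromine–lithium exchange followed by Weinreb ketone synthesis should give the methyl ketone, because the chelated tetrahedral adduct persists until work-up and prevents a second addition.

Step 7
Reactants: 12 1-[3-methoxy-4-(methoxymethoxy)-2-prenylphenyl]ethan-1-one; 5 2-formyl-3,5-bis(methoxymethoxy)-6-prenylphenyl trifluoromethanesulfonate
Product: 14 racemic 2-{1-hydroxy-3-[3-methoxy-4-(methoxymethoxy)-2-prenylphenyl]-3-oxopropyl}-3,5-bis(methoxymethoxy)-6-prenylphenyl trifluoromethanesulfonate, via lithium enolate 13 (not isolated)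
Conditions: LiN(i-Pr)2, THF, −78 °C; 5, −78 °C; AcOH, −78 °C
Reagents that add atoms: none
Why: Directed aldol addition of the preformed kinetic lithium enolate to the non-enolisable aldehyde forms C3–C4; C4 arises racemic, which does not matter because it becomes the ketone in step 12, and the cold acidic quench should forestall retro-aldol and dehydration.

Step 8
Reactants: 14 racemic aldol adduct
Product: 15 racemic 2-{1-[(tert-butyldimethylsilyl)oxy]-3-[3-methoxy-4-(methoxymethoxy)-2-prenylphenyl]-3-oxopropyl}-3,5-bis(methoxymethoxy)-6-prenylphenyl trifluoromethanesulfonate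
Conditions: TBSOTf, 2,6-lutidine, CH2Cl2, −78 °C
Reagents that add atoms: tert-butyldimethylsilyl trifluoromethanesulfonate (TBSOTf), CC(C)(C)[Si](C)(C)OS(=O)(=O)C(F)(F)F
Why: Silylation of the hindered benzylic hydroxyl with the silyl triflate and a non-nucleophilic base is fast at low temperature and should remove the retro-aldol and elimination liability of the β-hydroxy ketone before the reduction.

Step 9
Reactants: 15 racemic silyloxy ketone
Product: 16 2-{(3S)-1-[(tert-butyldimethylsilyl)oxy]-3-hydroxy-3-[3-methoxy-4-(methoxymethoxy)-2-prenylphenyl]propyl}-3,5-bis(methoxymethoxy)-6-prenylphenyl trifluoromethanesulfonate (both epimers at the silyloxy carbon)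
Conditions: (R)-2-methyl-CBS-oxazaborolidine (20 mol%), catecholborane, toluene, −78 → −40 °C
Reagents that add atoms: none
Why: Corey–Bakshi–Shibata reduction: the ketone binds the oxazaborolidine boron with its aryl group (large) away from the catalyst and its CH2 group (small) toward it, and hydride from the nitrogen-bound borane reaches one face only, which with the (R)-catalyst should set C2 as (S) regardless of the remote C4 centre; catecholborane spares the prenyl alkenes.

Step 10
Reactants: 16 (S)-carbinol triflate (C4 epimer mixture)
Product: 17 (2S)-4-[(tert-butyldimethylsilyl)oxy]-2-[3-methoxy-4-(methoxymethoxy)-2-prenylphenyl]-5,7-bis(methoxymethoxy)-8-prenylchromane (both C4 epimers)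
Conditions: Pd(OAc)2 (5 mol%), rac-2-(di-tert-butylphosphino)-1,1'-binaphthyl (6 mol%), Cs2CO3, toluene, 80 °C
Reagents that add atoms: none
Why: Zerovalent palladium carrying the bulky dialkylbiarylphosphine inserts into the C8a–O bond of the aryl triflate, the carbonate deprotonates the C2 hydroxyl once it is bound to the arylpalladium centre, and C(sp2)–O reductive elimination forms O1–C8a. The closest known reaction type is the intramolecular Buchwald–Hartwig etherification of aryl halides and sulfonates with tethered secondary alcohols to give chromans. Ring C (O1, C2, C3, C4, C4a, C8a) is closed by reductive elimination from a seven-membered aryl(alkoxo)palladium chelate (Pd, C8a, C4a, C4, C3, C2, O1), which contracts to the six-membered oxygen ring. No stereocentre is created: the C2–O bond is never broken, so the (S) configuration from step 9 is carried through with retention, and C4 stays an epimer mixture. The step needs reductive elimination to outrun β-hydride elimination of the secondary benzylic alkoxide and needs the triflate S–O bond to survive; the di-tert-butylphosphine ligand, the two ortho substituents at C8a (prenyl and the C4 side chain) that speed reductive elimination, and the weak heterogeneous carbonate base in toluene should secure both. Only the C2 oxygen can cyclise, since the C4 oxygen is silylated and could in any case close only a four-membered ring.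

Step 11
Reactants: 17 (2S)-4-silyloxyflavan
Product: 18 (2S)-2-[3-methoxy-4-(methoxymethoxy)-2-prenylphenyl]-5,7-bis(methoxymethoxy)-8-prenylchroman-4-ol (both C4 epimers)
Conditions: Bu4NF, THF, 0 °C → rt
Reagents that add atoms: none
Why: Fluoride-induced desilylation, driven by Si–F bond formation, should free the C4 hydroxyl without touching the MOM ethers, the C2 aryl ether stereocentre or the prenyl groups.

Step 12
Reactants: 18 (2S)-flavan-4-ol
Product: 19 (2S)-2-[3-methoxy-4-(methoxymethoxy)-2-prenylphenyl]-5,7-bis(methoxymethoxy)-8-prenylchroman-4-one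
Conditions: Dess–Martin periodinane, NaHCO3, CH2Cl2, 0 °C → rt
Reagents that add atoms: none
Why: Dess–Martin oxidation of the benzylic secondary alcohol under buffered, non-basic conditions should convert both C4 epimers into the one chroman-4-one without opening ring C to a chalcone, so C2 stays (S).

Step 13
Reactants: 19 (2S)-tris-MOM flavanone
Product: 20 (2S)-5,7-dihydroxy-2-(4-hydroxy-3-methoxy-2-prenylphenyl)-8-prenylchroman-4-one (CNP0282226.1)
Conditions: HCl (1.25 M in MeOH), 40 °C
Reagents that add atoms: none
Why: Acid-catalysed acetal exchange with methanol removes the three MOM groups as dimethoxymethane, and mild methanolic acid at moderate temperature should leave the prenyl groups uncyclised and C2 unchanged.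

**Compound list**

1 | 2,4,6-trihydroxybenzaldehyde | O=Cc1c(O)cc(O)cc1O | starting material
2 | prenyl bromide (1-bromo-3-methylbut-2-ene) | CC(C)=CCBr | starting material
3 | 2,4,6-trihydroxy-3-prenylbenzaldehyde | O=Cc1c(O)cc(O)c(CC=C(C)C)c1O | intermediate
4 | 2-hydroxy-4,6-bis(methoxymethoxy)-3-prenylbenzaldehyde | O=Cc1c(OCOC)cc(OCOC)c(CC=C(C)C)c1O | intermediate
5 | 2-formyl-3,5-bis(methoxymethoxy)-6-prenylphenyl trifluoromethanesulfonate | O=Cc1c(OCOC)cc(OCOC)c(CC=C(C)C)c1OS(=O)(=O)C(F)(F)F | intermediate
6 | 4-bromo-2-methoxyphenol | COc1cc(Br)ccc1O | starting material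
7 | 4-bromo-2-methoxy-1-(methoxymethoxy)benzene | COCOc1ccc(Br)cc1OC | intermediate
8 | [6-bromo-2-methoxy-3-(methoxymethoxy)phenyl]lithium (not isolated) | COCOc1ccc(Br)c([Li])c1OC | intermediate
9 | [6-bromo-2-methoxy-3-(methoxymethoxy)phenyl]copper (not isolated) | COCOc1ccc(Br)c([Cu])c1OC | intermediate
10 | 1-bromo-3-methoxy-4-(methoxymethoxy)-2-prenylbenzene | COCOc1ccc(Br)c(CC=C(C)C)c1OC | intermediate
11 | [3-methoxy-4-(methoxymethoxy)-2-prenylphenyl]lithium (not isolated) | COCOc1ccc([Li])c(CC=C(C)C)c1OC | intermediate
12 | 1-[3-methoxy-4-(methoxymethoxy)-2-prenylphenyl]ethan-1-one | CC(=O)c1ccc(OCOC)c(OC)c1CC=C(C)C | intermediate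
13 | lithium 1-[3-methoxy-4-(methoxymethoxy)-2-prenylphenyl]ethen-1-olate (not isolated) | C=C(O[Li])c1ccc(OCOC)c(OC)c1CC=C(C)C | intermediate
14 | racemic aldol adduct (β-hydroxy ketone, ring A triflate) | COc1c(OCOC)ccc(C(=O)CC(O)c2c(OCOC)cc(OCOC)c(CC=C(C)C)c2OS(=O)(=O)C(F)(F)F)c1CC=C(C)C | intermediate
15 | racemic TBS ether of 14 (β-silyloxy ketone) | COc1c(OCOC)ccc(C(=O)CC(O[Si](C)(C)C(C)(C)C)c2c(OCOC)cc(OCOC)c(CC=C(C)C)c2OS(=O)(=O)C(F)(F)F)c1CC=C(C)C | intermediate
16 | (S)-carbinol triflate, C4 epimer mixture (key-step precursor) | COc1c(OCOC)ccc([C@@H](O)CC(O[Si](C)(C)C(C)(C)C)c2c(OCOC)cc(OCOC)c(CC=C(C)C)c2OS(=O)(=O)C(F)(F)F)c1CC=C(C)C | intermediate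
17 | (2S)-4-(tert-butyldimethylsilyloxy)flavan, C4 epimer mixture (key-step product) | COc1c(OCOC)ccc([C@@H]2CC(O[Si](C)(C)C(C)(C)C)c3c(OCOC)cc(OCOC)c(CC=C(C)C)c3O2)c1CC=C(C)C | intermediate
18 | (2S)-flavan-4-ol, C4 epimer mixture | COc1c(OCOC)ccc([C@@H]2CC(O)c3c(OCOC)cc(OCOC)c(CC=C(C)C)c3O2)c1CC=C(C)C | intermediate
19 | (2S)-tris-MOM flavanone | COc1c(OCOC)ccc([C@@H]2CC(=O)c3c(OCOC)cc(OCOC)c(CC=C(C)C)c3O2)c1CC=C(C)C | intermediate
20 | (2S)-5,7-dihydroxy-2-(4-hydroxy-3-methoxy-2-prenylphenyl)-8-prenylchroman-4-one | COc1c(O)ccc([C@@H]2CC(=O)c3c(O)cc(O)c(CC=C(C)C)c3O2)c1CC=C(C)C | target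

**Step count**

Total: 13 steps. Longest linear sequence: 10 steps (steps 1–3 or 4–6, then 7–13).

**Steps most likely to fail**

Step 10 (key step). The palladium alkoxide may undergo β-hydride elimination instead of reductive elimination, the triflyl group may be lost by S–O cleavage at the hindered, electron-rich arene, or the silyl group may migrate from the C4 oxygen to the C2 oxygen under carbonate; each consumes 16 without closing ring C. The fallback forms O1–C2 instead, with inversion, by known chemistry. It sets out from ketone 15, which is reduced with the enantiomeric (S)-2-methyl-CBS-oxazaborolidine and catecholborane to the (R)-carbinol triflate F1. The aryl triflate is then cleaved with Et4NOH in dioxane at rt to give the (R)-carbinol phenol F2. Intramolecular Mitsunobu etherification (PPh3, DIAD, toluene, 0 °C) lets the C8a phenol displace the activated C2 oxygen with inversion, giving the (2S)-flavan and rejoining the route at 17. Low temperature and a non-polar solvent are chosen to keep the displacement bimolecular at this electron-rich benzylic carbon.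

Step 9. Facial selectivity may erode because the ortho-prenyl aryl group is twisted and the branched silyloxy chain is bulky, and uncatalysed borane reduction or hydroboration of the prenyl alkenes may compete. The fallback replaces boron hydride chemistry by Noyori–Ikariya asymmetric transfer hydrogenation, which recognises the aryl group by a CH/π contact rather than by size and contains no hydroborating species. It sets out from 15 and uses RuCl[(S,S)-TsDPEN](p-cymene) in HCO2H/Et3N (5:2) at rt to 40 °C; this should deliver the (S)-carbinol and comes back to the route at 16. This fallback makes no new compound (F0).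

Step 1. Over-alkylation to di-C-prenyl products and O-alkylation of the ambident phenoxide may dominate, and site selection in the following MOM protection may be imperfect. The fallback introduces the prenyl group by a sigmatropic route after protection. It sets out from 1, which is treated with MOMCl (2 equiv) and i-Pr2NEt to give 2-hydroxy-4,6-bis(methoxymethoxy)benzaldehyde F3. The remaining phenol is converted with methyl 2-methylbut-3-en-2-yl carbonate and Pd(PPh3)4 (THF, 0 °C) into the 1,1-dimethylallyl aryl ether F4. Heating in toluene at 110 °C should bring about aromatic Claisen [3,3] rearrangement to the only free ortho carbon, which gives the ortho-prenyl phenol directly and rejoins the route at 4, bypassing 3.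

**Further compounds**

F1 | step 10 | (R)-carbinol triflate, C2 epimer of 16 (C4 epimer mixture) | COc1c(OCOC)ccc([C@H](O)CC(O[Si](C)(C)C(C)(C)C)c2c(OCOC)cc(OCOC)c(CC=C(C)C)c2OS(=O)(=O)C(F)(F)F)c1CC=C(C)C
F2 | step 10 | (R)-carbinol phenol (C4 epimer mixture) | COc1c(OCOC)ccc([C@H](O)CC(O[Si](C)(C)C(C)(C)C)c2c(OCOC)cc(OCOC)c(CC=C(C)C)c2O)c1CC=C(C)C
F0 | step 9 | none | none
F3 | step 1 | 2-hydroxy-4,6-bis(methoxymethoxy)benzaldehyde | O=Cc1c(O)cc(OCOC)cc1OCOC
F4 | step 1 | 2-[(2-methylbut-3-en-2-yl)oxy]-4,6-bis(methoxymethoxy)benzaldehyde | O=Cc1c(OCOC)cc(OCOC)cc1OC(C)(C)C=C
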